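**Plan**
- Retrosynthetic cuts, in order: (a) the CH2–CH2 bond between the second and third carbon of the (CH2)12 bridge counted from ring A, traced back to a ring alkene and ring-closing metathesis; (b) the ring A carbon–oxygen bond of the diaryl ether; (c) the ring A–allyl and ring B–undecenyl aryl–CH2 bonds.
- Forward: ring A (3,5-dibromoanisole) receives its allyl group and ring B (4-bromo-2,6-dimethoxyphenol) its undec-10-enyl chain; the two arenes are joined at oxygen; only then is the 20-membered ring closed within the chain; hydrogenation and demethylation finish.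
- Enabling feature: the bridge leaves ring A through a benzylic CH2, so the bond to be made is the β,γ bond of an allyl group on ring A. The bent ether oxygen (C–O–C about 120°) and the meta position of that allyl group fold the short arm back along ring B, whose para position the twelve-carbon bridge reaches without strain.
- Closing the ring in the chain, far from the oxygen bridge, lets the hindered ether to the doubly ortho-oxygenated ring B be made intermolecularly, where it can be forced.
- Stereochemistry: the target has no stereocentre and no stereogenic double bond; the E/Z mixture from ring closure is erased by hydrogenation.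

Key step: step 4

Remark: all four starting materials are taken to be catalogue compounds; the methyl ethers serve as the only protecting groups.

**Step 1**
Reactants: 1 1,3-dibromo-5-methoxybenzene; 2 3-bromoprop-1-ene (allyl bromide)
Product: 4 1-bromo-3-methoxy-5-(prop-2-en-1-yl)benzene, via (3-bromo-5-methoxyphenyl)lithium 3 (not isolated)
Conditions: n-BuLi (1.0 equiv), Et2O, −78 °C; then CuBr·SMe2 (5 mol%), 2 (1.3 equiv), −78 °C to rt
Reagents that add atoms: none
Why: Bromine–lithium exchange on one of the two equivalent C–Br bonds is fast at −78 °C and stops after one exchange because the aryllithium resists a second one, and copper-catalysed allylic substitution on allyl bromide (SN2 and SN2′ give the same product) then forms the aryl–allyl bond without moving the double bond.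

**Step 2**
Reactants: 5 11-bromoundec-1-ene; 6 4-bromo-2,6-dimethoxyphenol
Product: 8 2,6-dimethoxy-4-(undec-10-en-1-yl)phenol, via undec-10-en-1-ylzinc bromide 7 (not isolated)
Conditions: Zn dust, LiCl, THF, 50 °C; then 6, Pd(OAc)2 (2 mol%), SPhos (4 mol%), THF, 25 °C, slow addition of the zinc reagent (1.5 equiv)
Reagents that add atoms: none
Why: Negishi C(sp3)–C(sp2) cross-coupling, in which LiCl-assisted zinc insertion into the primary bromide gives an alkylzinc bromide that tolerates the terminal alkene, the electron-rich biarylphosphine lets zerovalent palladium add to the electron-rich aryl bromide and makes reductive elimination faster than β-hydride elimination, and slow addition lets transmetalation outpace protonolysis by the free phenol.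

**Step 3**
Reactants: 8 2,6-dimethoxy-4-(undec-10-en-1-yl)phenol; 4 1-bromo-3-methoxy-5-(prop-2-en-1-yl)benzene
Product: 9 1,3-dimethoxy-2-[3-methoxy-5-(prop-2-en-1-yl)phenoxy]-5-(undec-10-en-1-yl)benzene
Conditions: CuI (10 mol%), picolinic acid (20 mol%), K3PO4 (2 equiv), DMSO, 90 °C, Ar
Reagents that add atoms: none
Why: Ullmann-type copper-catalysed diaryl ether synthesis, in which the picolinate-ligated monovalent copper phenoxide of the electron-rich, doubly ortho-substituted phenol 8 adds oxidatively to the unhindered aryl bromide 4 and eliminates the ether, with a ligand suited to hindered phenols and a phosphate base too weak to move either double bond.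

**Step 4**
Reactants: 9 1,3-dimethoxy-2-[3-methoxy-5-(prop-2-en-1-yl)phenoxy]-5-(undec-10-en-1-yl)benzene
Product: 10 tri-O-methyl cyclophane alkene 1^5,3^2,3^6-trimethoxy-2-oxa-1(1,3),3(1,4)-dibenzenacyclopentadecaphan-13-ene (E/Z mixture)
Conditions: second-generation Grubbs catalyst RuCl2(H2IMes)(PCy3)(=CHPh) (10 mol%, two portions), 1,4-benzoquinone (20 mol%), CH2Cl2 (1 mM), 40 °C, Ar purge
Reagents that add atoms: none
Why: Ring-closing olefin metathesis by the Chauvin mechanism: the ruthenium benzylidene exchanges onto one of the two monosubstituted alkenes of 9, the resulting alkylidene adds across the other vinyl group to a ruthenacyclobutane, and cycloreversion releases ethene and the ring alkene, so the new carbon–carbon bond joins the former internal allyl carbon on ring A to the former C10 of the undecenyl chain on ring B. The closest known reaction type is the macrocyclic ring-closing metathesis of biaryl- and diaryl ether-tethered α,ω-dienes at a chain position remote from the aryl–aryl junction, as used for resorcinol-derived cyclophanes. One ring is closed, the 20-membered meta,para-cyclophane ring, by end-to-end macrocyclization of two chain termini with the new double bond inside the ring (endo mode). No stereocentre is created, and the E/Z ratio of the ring alkene is of no consequence because step 5 saturates it. The step needs ring closure to outrun intermolecular metathesis and needs the allyl double bond to stay out of conjugation with ring A. The first is secured by the bent ether oxygen and the meta placement of the allyl group on ring A, which fold the short arm back along ring B toward the long flexible undecenyl arm in a strain-free ring, helped by 1 mM dilution and ethene removal, and the second by 1,4-benzoquinone, which intercepts ruthenium hydrides.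

**Step 5**
Reactants: 10 tri-O-methyl cyclophane alkene (E/Z mixture)
Product: 11 tri-O-methyl saturated cyclophane 1^5,3^2,3^6-trimethoxy-2-oxa-1(1,3),3(1,4)-dibenzenacyclopentadecaphane
Conditions: H2 (1 atm), 10% Pd/C, EtOAc, rt
Reagents that add atoms: none
Why: Heterogeneous catalytic hydrogenation saturates the unhindered 1,2-disubstituted ring alkene, so both geometric isomers converge on one product, and leaves the aryl methyl ethers, the diaryl ether and the arenes untouched at one atmosphere and room temperature.

**Step 6**
Reactants: 11 tri-O-methyl saturated cyclophane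
Product: 13 target cyclophane triol 2-oxa-1(1,3),3(1,4)-dibenzenacyclopentadecaphane-1^5,3^2,3^6-triol, via tris(dibromoboryl) ether 12 (not isolated)
Conditions: BBr3 (6 equiv), CH2Cl2, −78 °C to rt; then H2O, 0 °C
Reagents that add atoms: none
Why: Lewis acid-mediated cleavage of aryl methyl ethers (BBr3 demethylation), in which boron binds each methoxy oxygen and bromide removes the methyl group by SN2 attack, a pathway closed to the diaryl ether whose oxygen carries only sp2 carbons, and aqueous work-up hydrolyses the aryloxyboron bromides to the free triol.

**Compound list**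
1 | 1,3-dibromo-5-methoxybenzene (3,5-dibromoanisole) | COc1cc(Br)cc(Br)c1 | starting material
2 | 3-bromoprop-1-ene (allyl bromide) | C=CCBr | starting material
3 | (3-bromo-5-methoxyphenyl)lithium (not isolated) | [Li]c1cc(Br)cc(OC)c1 | intermediate
4 | 1-bromo-3-methoxy-5-(prop-2-en-1-yl)benzene | C=CCc1cc(Br)cc(OC)c1 | intermediate
5 | 11-bromoundec-1-ene | C=CCCCCCCCCCBr | starting material
6 | 4-bromo-2,6-dimethoxyphenol | COc1cc(Br)cc(OC)c1O | starting material
7 | undec-10-en-1-ylzinc bromide (not isolated) | C=CCCCCCCCCC[Zn]Br | intermediate
8 | 2,6-dimethoxy-4-(undec-10-en-1-yl)phenol | C=CCCCCCCCCCc1cc(OC)c(O)c(OC)c1 | intermediate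
9 | 1,3-dimethoxy-2-[3-methoxy-5-(prop-2-en-1-yl)phenoxy]-5-(undec-10-en-1-yl)benzene | C=CCCCCCCCCCc1cc(OC)c(Oc2cc(CC=C)cc(OC)c2)c(OC)c1 | intermediate
10 | tri-O-methyl cyclophane alkene, 1^5,3^2,3^6-trimethoxy-2-oxa-1(1,3),3(1,4)-dibenzenacyclopentadecaphan-13-ene, E/Z mixture: 5-methoxy-1,3-phenylene ring A and 2,6-dimethoxy-1,4-phenylene ring B joined by an ether oxygen and by the bridge ring A–CH2–CH=CH–(CH2)9–ring B | COc1cc2cc(c1)Oc1c(OC)cc(cc1OC)CCCCCCCCCC=CC2 | intermediate
11 | tri-O-methyl saturated cyclophane, 1^5,3^2,3^6-trimethoxy-2-oxa-1(1,3),3(1,4)-dibenzenacyclopentadecaphane: same rings joined by the ether oxygen and a (CH2)12 bridge | COc1cc2cc(c1)Oc1c(OC)cc(cc1OC)CCCCCCCCCCCC2 | intermediate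
12 | tris(dibromoboryl) ether of the target, each of the three phenolic oxygens carrying BBr2 (not isolated) | BrB(Br)Oc1cc2cc(c1)Oc1c(OB(Br)Br)cc(cc1OB(Br)Br)CCCCCCCCCCCC2 | intermediate
13 | 2-oxa-1(1,3),3(1,4)-dibenzenacyclopentadecaphane-1^5,3^2,3^6-triol: 5-hydroxy-1,3-phenylene ring A and 2,6-dihydroxy-1,4-phenylene ring B joined by an ether oxygen and a (CH2)12 bridge, achiral | Oc1cc2cc(c1)Oc1c(O)cc(cc1O)CCCCCCCCCCCC2 | target

**Totals**
Total steps: 6. Longest linear sequence: 5 steps (steps 2, 3, 4, 5, 6; equally steps 1, 3, 4, 5, 6).

**Steps most likely to fail**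

Step 4 (ring-closing metathesis). Intermolecular metathesis may outrun ring closure at any practical dilution and give oligomers. Ruthenium hydride-mediated migration of the allyl double bond before closure would contract the ring by one carbon. The fallback closes the macrocycle at the ether oxygen instead and sets out from 4 and 8. Cross-metathesis of 8 with an excess of 4 (second-generation Grubbs catalyst RuCl2(H2IMes)(PCy3)(=CHPh), 1,4-benzoquinone, CH2Cl2, 40 °C, 0.2 M, fast at this concentration) should give (E/Z)-4-[12-(3-bromo-5-methoxyphenyl)dodec-10-en-1-yl]-2,6-dimethoxyphenol F1. Homogeneous hydrogenation with H2 and RhCl(PPh3)3 in toluene/EtOH, which spares the aryl bromide, should give 4-[12-(3-bromo-5-methoxyphenyl)dodecyl]-2,6-dimethoxyphenol F2. Intramolecular Ullmann etherification of F2 (CuI, picolinic acid, K3PO4, DMSO, 90 °C, slow addition to 5 mM) should close the ring and come back to the route at 11.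

Step 3 (Ullmann etherification). Copper phenoxide formation and coupling may be slow at the doubly ortho-substituted oxygen, and prolonged heating with base may move the allyl double bond of 4 into conjugation. The fallback makes the ether before the allyl group is present and sets out from 8 and 1. Coupling of 8 with a threefold excess of dibromide 1 under forcing conditions (CuI, picolinic acid, K3PO4, DMSO, 110 °C) should give 2-(3-bromo-5-methoxyphenoxy)-1,3-dimethoxy-5-(undec-10-en-1-yl)benzene F3. Bromine–lithium exchange (n-BuLi, THF, −78 °C) should give {3-[2,6-dimethoxy-4-(undec-10-en-1-yl)phenoxy]-5-methoxyphenyl}lithium F4, which is allylated in the same flask with 2 (CuBr·SMe2 cat.) and comes back to the route at 9.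

Step 2 (Negishi coupling on the free phenol). The phenolic OH may protonate the alkylzinc reagent, and oxidative addition to the electron-rich bromophenol may be slow, so the zinc reagent is consumed without coupling. The fallback protects the phenol and reverses the polarity of the coupling; it sets out from 6 and uses 5 as the electrophile. NaH and chloromethyl methyl ether (COCCl) in THF at 0 °C should give 5-bromo-1,3-dimethoxy-2-(methoxymethoxy)benzene F5. Magnesium in THF should give [3,5-dimethoxy-4-(methoxymethoxy)phenyl]magnesium bromide F6, which is coupled in the same flask with 5 under Li2CuCl4 catalysis (3 mol%, THF/NMP, 0 °C to rt) to 1,3-dimethoxy-2-(methoxymethoxy)-5-(undec-10-en-1-yl)benzene F7. HCl in MeOH at 50 °C should remove the acetal and come back to the route at 8.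

**Further compounds**
F1 | step 4 | (E/Z)-4-[12-(3-bromo-5-methoxyphenyl)dodec-10-en-1-yl]-2,6-dimethoxyphenol | COc1cc(Br)cc(CC=CCCCCCCCCCc2cc(OC)c(O)c(OC)c2)c1
F2 | step 4 | 4-[12-(3-bromo-5-methoxyphenyl)dodecyl]-2,6-dimethoxyphenol | COc1cc(Br)cc(CCCCCCCCCCCCc2cc(OC)c(O)c(OC)c2)c1
F3 | step 3 | 2-(3-bromo-5-methoxyphenoxy)-1,3-dimethoxy-5-(undec-10-en-1-yl)benzene | C=CCCCCCCCCCc1cc(OC)c(Oc2cc(Br)cc(OC)c2)c(OC)c1
F4 | step 3 | {3-[2,6-dimethoxy-4-(undec-10-en-1-yl)phenoxy]-5-methoxyphenyl}lithium | C=CCCCCCCCCCc1cc(OC)c(Oc2cc([Li])cc(OC)c2)c(OC)c1
F5 | step 2 | 5-bromo-1,3-dimethoxy-2-(methoxymethoxy)benzene | COCOc1c(OC)cc(Br)cc1OC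
F6 | step 2 | [3,5-dimethoxy-4-(methoxymethoxy)phenyl]magnesium bromide | COCOc1c(OC)cc([Mg]Br)cc1OC
F7 | step 2 | 1,3-dimethoxy-2-(methoxymethoxy)-5-(undec-10-en-1-yl)benzene | C=CCCCCCCCCCc1cc(OC)c(OCOC)c(OC)c1
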